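## Retrosynthetic overview

1. There is one strategic disconnection, the C8(sp2)–CH2(sp3) bond. It is made by a light-driven nickel decarboxylative coupling of an 8-iodoapigenin tris-MOM ether with the redox-active ester of a C11 acid, and CO2 is the traceless handle.
2. The C11 acid, (3R)-6-methyl-3-isopropenylhept-6-enoic acid, comes from Wittig methylenation of a keto acid. The keto acid comes from Pinnick oxidation of a keto aldehyde, which comes from oxidative ring opening of (+)-limonene oxide. C4 of limonene becomes the only stereocentre of the target.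
3. The iodide comes from apigenin by capping all three phenols as MOM ethers, followed by C8-selective iodination.
4. No ring is formed. Rings A, C and B are bought intact in apigenin, and the only ring event is the opening of the limonene carbocycle.
5. The endgame is removal of the three MOM groups.

Assumption: commercial (+)-limonene oxide is the (4R) cis/trans mixture. Both epoxide carbons lose their stereochemistry in step 1, so it is used as bought. The stereocentre of the target SMILES reads as (R).

## Route

Step 1
Reactants: 1 (+)-limonene oxide, (4R)-1-methyl-4-(prop-1-en-2-yl)-7-oxabicyclo[4.1.0]heptane (cis/trans mixture)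
Product: 3 (3R)-6-oxo-3-(prop-1-en-2-yl)heptanal, via limonene-1,2-diol 2 (not isolated)
Conditions: H5IO6 (1.2 equiv), THF/H2O 4:1, 0 °C to rt, 2 h
Reagents that add atoms: water, O
Why: Acid-assisted epoxide hydrolysis followed by periodate (Malaprade) glycol cleavage opens only the oxygenated C1–C2 bond, leaves the 1,1-disubstituted alkene alone, and does not touch the (R) centre, which simply becomes C3 of the chain.

Step 2
Reactants: 3 (3R)-6-oxo-3-(prop-1-en-2-yl)heptanal
Product: 4 (3R)-6-oxo-3-(prop-1-en-2-yl)heptanoic acid
Conditions: NaClO2 (1.5 equiv), NaH2PO4 (1.5 equiv), 2-methyl-2-butene (10 equiv), t-BuOH/H2O, 0 °C to rt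
Reagents that add atoms: sodium chlorite (NaClO2), [Na+].[O-]Cl=O
Why: Pinnick oxidation is selective for the aldehyde, the scavenger removes HOCl so the isopropenyl group survives, and the stereocentre is beta to the carbonyl and cannot epimerise.

Step 3
Reactants: 4 (3R)-6-oxo-3-(prop-1-en-2-yl)heptanoic acid
Product: 5 (3R)-6-methyl-3-(prop-1-en-2-yl)hept-6-enoic acid
Conditions: Ph3PCH3Br (2.5 equiv), KOtBu (3.5 equiv), THF, 0 °C to rt; 1 M HCl work-up
Reagents that add atoms: methyltriphenylphosphonium bromide, C[P+](c1ccccc1)(c1ccccc1)c1ccccc1.[Br-]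
Why: In this Wittig methylenation the carboxylate formed first is inert to the ylide, only the methyl ketone is olefinated, and the stereocentre (beta to the carboxylate, gamma to the ketone) has no acidic hydrogen.

Step 4
Reactants: 6 apigenin, 5,7-dihydroxy-2-(4-hydroxyphenyl)-4H-chromen-4-one
Product: 7 5,7-bis(methoxymethoxy)-2-[4-(methoxymethoxy)phenyl]-4H-chromen-4-one (apigenin tris-MOM ether)
Conditions: NaH (4.5 equiv), MOMCl (4.5 equiv), DMF, 0 °C to rt
Reagents that add atoms: chloromethyl methyl ether (MOMCl), COCCl
Why: This is a Williamson-type O-alkylation with a hard electrophile; NaH also frees the chelated 5-OH, and capping that group is what steers the next step to C8.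

Step 5
Reactants: 7 apigenin tris-MOM ether
Product: 8 8-iodo-5,7-bis(methoxymethoxy)-2-[4-(methoxymethoxy)phenyl]-4H-chromen-4-one
Conditions: NIS (1.1 equiv), DMF, rt, dark
Reagents that add atoms: N-iodosuccinimide, O=C1CCC(=O)N1I
Why: Electrophilic aromatic iodination of fully O-alkylated 5,7-dioxygenated flavones goes to C8 (C6 takes over only when 5-OH is free), C6 is also the more crowded site between two MOM ethers, ring B and C3 are much less nucleophilic, and the neutral medium keeps the acetals intact.

Step 6
Reactants: 5 (3R)-6-methyl-3-(prop-1-en-2-yl)hept-6-enoic acid; 8 8-iodoapigenin tris-MOM ether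
Product: 10 8-[(2R)-5-methyl-2-(prop-1-en-2-yl)hex-5-en-1-yl]-5,7-bis(methoxymethoxy)-2-[4-(methoxymethoxy)phenyl]-4H-chromen-4-one, via redox-active ester 9 (not isolated)
Conditions: 5 (1.6 equiv), N-hydroxyphthalimide (1.6 equiv), DIC (1.6 equiv), DMA, rt, 2 h; then 8 (1.0 equiv), NiBr2(dme) (20 mol %), dtbbpy (24 mol %), Hantzsch ester (2.5 equiv), NaHCO3 (3 equiv), DMA (0.2 M), 427 nm LED, 25 °C, Ar, 16 h
Reagents that add atoms: N-hydroxyphthalimide, O=C1c2ccccc2C(=O)N1O (its atoms are found in 9 only, none of them in 10)
Why: Proposed new method: a photocatalyst-free, light-driven nickel decarboxylative cross-electrophile arylation carried over to substrates on which it has not been shown, namely an 8-iodoflavone (an aryl iodide flanked by two oxygen substituents on a light-absorbing, reducible chromone) and a primary radical that carries both a homoallyl and a 5-methylhex-5-enyl radical clock; the Hantzsch ester and 9 form an electron donor–acceptor complex whose excitation at 427 nm (outside the absorption of 8) causes single-electron transfer, N–O cleavage and loss of CO2 to give the primary radical, zerovalent nickel made by the same reductant inserts into the weak C8–I bond, the aryl nickel iodide (divalent nickel, about 40 mM) traps the radical at roughly 10^6–10^7 M-1 s-1 and so outruns 5-exo/6-endo closure (about 10^4 s-1, slowed by the 5-methyl group) and the 1,2-vinyl shift, reductive elimination from trivalent nickel forges C8–CH2, and the stereocentre is beta to the radical carbon, breaks no bond and keeps the limonene configuration; the closest known reaction type is the nickel-catalysed reductive coupling of N-acyloxyphthalimides with simple aryl halides, driven by zinc or by Hantzsch ester and light.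

Step 7
Reactants: 10 coupled tris-MOM ether
Product: 11 5,7-dihydroxy-2-(4-hydroxyphenyl)-8-[(2R)-5-methyl-2-(prop-1-en-2-yl)hex-5-en-1-yl]-4H-chromen-4-one (target)
Conditions: 1.25 M HCl in MeOH, CH2Cl2, 35 °C, about 3 h, stopped at full conversion
Reagents that add atoms: none
Why: Acid-catalysed acetal exchange with methanol, as used to unmask 8-prenyl and 8-lavandulyl flavonoids, cleaves the aryl MOM ethers much faster than dilute acid protonates the isobutene-type alkenes, and it is far too mild for a Wessely–Moser 8-to-6 shift or for any change at the stereocentre.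

## Compound list

1 | (+)-limonene oxide, (4R)-1-methyl-4-(prop-1-en-2-yl)-7-oxabicyclo[4.1.0]heptane, cis/trans mixture | CC12CC[C@H](CC1O2)C(=C)C | starting material
2 | (4R)-p-menth-8-ene-1,2-diol (limonene-1,2-diol) | CC1(O)CC[C@H](CC1O)C(=C)C | intermediate
3 | (3R)-6-oxo-3-(prop-1-en-2-yl)heptanal | CC(=O)CC[C@H](CC=O)C(=C)C | intermediate
4 | (3R)-6-oxo-3-(prop-1-en-2-yl)heptanoic acid | CC(=O)CC[C@H](CC(=O)O)C(=C)C | intermediate
5 | (3R)-6-methyl-3-(prop-1-en-2-yl)hept-6-enoic acid | C=C(C)CC[C@H](CC(=O)O)C(=C)C | intermediate
6 | apigenin | O=c1cc(-c2ccc(O)cc2)oc2cc(O)cc(O)c12 | starting material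
7 | apigenin 5,7,4'-tris(methoxymethyl) ether | COCOc1ccc(cc1)-c1cc(=O)c2c(OCOC)cc(OCOC)cc2o1 | intermediate
8 | 8-iodoapigenin 5,7,4'-tris(methoxymethyl) ether | COCOc1ccc(cc1)-c1cc(=O)c2c(OCOC)cc(OCOC)c(I)c2o1 | intermediate
9 | 1,3-dioxoisoindolin-2-yl (3R)-6-methyl-3-(prop-1-en-2-yl)hept-6-enoate | C=C(C)CC[C@H](CC(=O)ON1C(=O)c2ccccc2C1=O)C(=C)C | intermediate
10 | 8-[(2R)-5-methyl-2-(prop-1-en-2-yl)hex-5-en-1-yl]apigenin 5,7,4'-tris(methoxymethyl) ether | C=C(C)CC[C@H](Cc1c(OCOC)cc(OCOC)c2c(=O)cc(-c3ccc(OCOC)cc3)oc12)C(=C)C | intermediate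
11 | 5,7-dihydroxy-2-(4-hydroxyphenyl)-8-[(2R)-5-methyl-2-(prop-1-en-2-yl)hex-5-en-1-yl]-4H-chromen-4-one | C=C(C)CC[C@H](Cc1c(O)cc(O)c2c(=O)cc(-c3ccc(O)cc3)oc12)C(=C)C | target

## Step count

Total step count: 7.
Longest linear sequence: 5 steps (steps 1, 2, 3, 6 and 7, from 1).

## Steps most likely to fail

**Step 6 (the proposed new step).**
- Risks: radical cyclisation onto the 5-methylhexenyl alkene, hydrogen transfer from the Hantzsch ester to the radical, hydrodeiodination of 8 back to 7, and slow insertion at the doubly ortho-oxygenated C8–I bond.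
- The fallback uses known chemistry. It sets out from 5 (partner 8 unchanged) and comes back at 10.
- Acid 5 is converted into isolated 9 (N-hydroxyphthalimide, DIC, cat. DMAP, CH2Cl2).
- Ester 9 undergoes the known copper-catalysed decarboxylative borylation (B2pin2, Cu(acac)2, LiOH·H2O, MgCl2, dioxane/DMF, rt). This gives 2-[(2S)-5-methyl-2-(prop-1-en-2-yl)hex-5-en-1-yl]-4,4,5,5-tetramethyl-1,3,2-dioxaborolane F1. The spatial arrangement is unchanged; the descriptor changes only because CH2B ranks below CH2CH2.
- KHF2 in MeOH/H2O then gives potassium trifluoro[(2S)-5-methyl-2-(prop-1-en-2-yl)hex-5-en-1-yl]borate F2.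
- A two-electron B-alkyl Suzuki–Miyaura coupling with 8 (Pd(OAc)2, RuPhos, K2CO3, toluene/H2O, 85 °C) delivers 10. This reaction class is already used on 8-iodoflavones, and no free radical is present at the C–C bond-forming stage.

**Step 7.**
- Risks: acid-induced closure of the freed 7-OH onto the isopropenyl group to give a 2,2-dimethylchroman, and addition of methanol to either alkene.
- The fallback moves the acid step to a point where no alkene is present and makes the last unmasking basic. It sets out from 8 and comes back at 11.
- Iodide 8 with HCl/MeOH at 50 °C gives 8-iodoapigenin F3.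
- Ac2O/pyridine gives 8-iodoapigenin 5,7,4'-triacetate F4.
- The step 6 coupling with 5 (through 9) gives 8-[(2R)-5-methyl-2-(prop-1-en-2-yl)hex-5-en-1-yl]apigenin 5,7,4'-triacetate F5.
- Catalytic K2CO3 in MeOH at 0 °C removes the acetates by transesterification and gives 11.

**Step 3.**
- Risks: the potassium keto-carboxylate is poorly soluble in THF, and the basic ylide may enolise the methyl ketone, which returns 4.
- The fallback replaces ylide chemistry by addition and elimination (Peterson olefination). It sets out from 4 and comes back at 5.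
- Me3SiCH2MgCl/CeCl3 (3 equiv, THF, −78 to 0 °C) first deprotonates the acid. As a barely basic organocerium it then adds to the ketone and gives (3R)-6-hydroxy-6-methyl-3-(prop-1-en-2-yl)-7-(trimethylsilyl)heptanoic acid F6. This is a mixture of C6 epimers, and that centre disappears in the next operation.
- KH in THF triggers the syn-elimination, and acidic work-up gives 5.

## Further compounds

F1 | step 6 | 2-[(2S)-5-methyl-2-(prop-1-en-2-yl)hex-5-en-1-yl]-4,4,5,5-tetramethyl-1,3,2-dioxaborolane | C=C(C)CC[C@H](CB1OC(C)(C)C(C)(C)O1)C(=C)C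
F2 | step 6 | potassium trifluoro[(2S)-5-methyl-2-(prop-1-en-2-yl)hex-5-en-1-yl]borate | C=C(C)CC[C@H](C[B-](F)(F)F)C(=C)C.[K+]
F3 | step 7 | 8-iodoapigenin | Oc1ccc(cc1)-c1cc(=O)c2c(O)cc(O)c(I)c2o1
F4 | step 7 | 8-iodoapigenin 5,7,4'-triacetate | CC(=O)Oc1ccc(cc1)-c1cc(=O)c2c(OC(C)=O)cc(OC(C)=O)c(I)c2o1
F5 | step 7 | 8-[(2R)-5-methyl-2-(prop-1-en-2-yl)hex-5-en-1-yl]apigenin 5,7,4'-triacetate | C=C(C)CC[C@H](Cc1c(OC(C)=O)cc(OC(C)=O)c2c(=O)cc(-c3ccc(OC(C)=O)cc3)oc12)C(=C)C
F6 | step 3 | (3R)-6-hydroxy-6-methyl-3-(prop-1-en-2-yl)-7-(trimethylsilyl)heptanoic acid | C[Si](C)(C)CC(C)(O)CC[C@H](CC(=O)O)C(=C)C
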